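Ring A is a 1,3,5-trioxygenated benzene whose C–OH, C–O(ring B) and C–O(ring C) carbons alternate with three CH carbons, so its six carbons are disconnected into three two-carbon units: one ketene and two aryl ethynyl ethers. Each hindered phenol oxygen of rings B and C is therefore bonded to an sp carbon before ring A exists. The key step, a Danheiser-type benzannulation, joins a 3-aryloxycyclobutenone carrying the ring C–ring D diaryl ether with the ethynyl ether of ring B and closes ring A as a 3,5-bis(aryloxy)phenol in one thermal operation. Rings B, C and D are bought as arenes; the C–O–D bond is made by SNAr, and all other phenols travel as benzyl ethers.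

Key step: step 12

Assumptions (remarks on the chemistry):
- Dichlorovinyl ethers 12 and 16 are drawn as the E isomers expected from anti addition to dichloroacetylene; the geometry is lost in the following step and does not matter.
- Where one step repeats the same event on one substrate (three O-benzylations in step 1, two fluoride displacements in step 4, two dechlorinations in step 11, eight debenzylations in step 13), the partly converted species are transient mixtures and are not numbered.
- Phenoxide salts formed by deprotonation of numbered phenols (steps 1, 3, 6, 8 and the closing base treatment of step 12) are the salt forms of those phenols and are not numbered separately.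
- Intermediate 25 forms as a racemate; its only stereocentre disappears in the next ring opening.

Step 1
Reactants: 1 2,4,6-trihydroxybenzaldehyde
Product: 2 2,4,6-tris(benzyloxy)benzaldehyde
Conditions: BnBr (3.5 equiv), K2CO3, DMF, 60 °C
Reagents that add atoms: benzyl bromide, BrCc1ccccc1
Why: Williamson O-benzylation of the three phenoxides; the formyl group lowers the C-nucleophilicity of the phloroglucinol ring so that O-alkylation should dominate, and warming in DMF overcomes the hydrogen bonds of the two ortho hydroxyls to the carbonyl.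

Step 2
Reactants: 2 2,4,6-tris(benzyloxy)benzaldehyde
Product: 4 2,4,6-tris(benzyloxy)phenol, via aryl formate 3 (not isolated)
Conditions: mCPBA, CH2Cl2, 0 °C to rt; aqueous Na2S2O3/NaHCO3 wash; then K2CO3 (cat.), MeOH/THF, rt
Reagents that add atoms: mCPBA (3-chloroperoxybenzoic acid), OOC(=O)c1cccc(Cl)c1
Why: Baeyer–Villiger (Dakin-type) oxidation in which the electron-rich di-ortho-alkoxy aryl group migrates in preference to hydride to give the aryl formate, which is methanolysed under mild base without touching the benzyl ethers.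

Step 3
Reactants: 4 2,4,6-tris(benzyloxy)phenol; 5 2,4,6-trifluorobenzaldehyde (1.2 equiv)
Product: 6 2,6-difluoro-4-[2,4,6-tris(benzyloxy)phenoxy]benzaldehyde
Conditions: K2CO3, DMF, 0 °C to rt
Reagents that add atoms: none
Why: Nucleophilic aromatic substitution through a Meisenheimer adduct stabilized by the para formyl group; the bulky di-ortho-substituted phenoxide should avoid the two fluorines flanking the formyl group and take the para fluorine, and the aryloxy group it introduces deactivates the ring against a second attack by this weak nucleophile.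

Step 4
Reactants: 6 2,6-difluoro-4-[2,4,6-tris(benzyloxy)phenoxy]benzaldehyde
Product: 7 2,6-bis(benzyloxy)-4-[2,4,6-tris(benzyloxy)phenoxy]benzaldehyde
Conditions: BnOH (2.3 equiv), NaH (2.2 equiv), THF/DMF, 0 °C (preformed BnONa added to 6), then 50 °C
Reagents that add atoms: benzyl alcohol, OCc1ccccc1
Why: Twofold SNAr of the two ortho fluorines, each activated by the adjacent formyl group, by preformed sodium benzyloxide; fluoride is by far the better leaving group at an activated position, so the para aryloxy group should stay in place when the alkoxide is held near two equivalents and the temperature is moderate.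

Step 5
Reactants: 7 2,6-bis(benzyloxy)-4-[2,4,6-tris(benzyloxy)phenoxy]benzaldehyde
Product: 9 2,6-bis(benzyloxy)-4-[2,4,6-tris(benzyloxy)phenoxy]phenol, via aryl formate 8 (not isolated)
Conditions: mCPBA, CH2Cl2, 0 °C to rt; aqueous Na2S2O3/NaHCO3 wash; then K2CO3 (cat.), MeOH/THF, rt
Reagents that add atoms: mCPBA (3-chloroperoxybenzoic acid), OOC(=O)c1cccc(Cl)c1
Why: Same Baeyer–Villiger oxidation and formate methanolysis as in step 2; the 2,4,6-trioxygenated aryl group migrates readily, and the diaryl ether and benzyl ethers are inert to peracid at 0 °C and to catalytic carbonate.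

Step 6
Reactants: 4 2,4,6-tris(benzyloxy)phenol; 10 trichloroethylene (2 equiv)
Product: 12 (E)-1,2-dichlorovinyl 2,4,6-tris(benzyloxy)phenyl ether, via dichloroacetylene 11 (not isolated)
Conditions: K2CO3, DMF, 70 °C
Reagents that add atoms: none
Why: Base-induced loss of HCl from trichloroethylene gives dichloroacetylene, a small linear electrophile to which even the hindered phenoxide adds in anti fashion, which is the established route from phenols to (E)-1,2-dichlorovinyl ethers.

Step 7
Reactants: 12 (E)-1,2-dichlorovinyl 2,4,6-tris(benzyloxy)phenyl ether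
Product: 15 ethynyl 2,4,6-tris(benzyloxy)phenyl ether, via chloroethynyl ether 13 (not isolated), via lithium acetylide 14 (not isolated)
Conditions: n-BuLi (2.3 equiv), THF, −78 °C; then H2O, −78 to 0 °C
Reagents that add atoms: none
Why: Established conversion of 1,2-dichlorovinyl ethers into ynol ethers, in which vinyl deprotonation and β-elimination of LiCl give the chloroalkyne, chlorine–lithium exchange gives the lithium acetylide and water protonates it; at −78 °C lithiation of the benzyl ethers or of the arene should not compete.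

Step 8
Reactants: 9 2,6-bis(benzyloxy)-4-[2,4,6-tris(benzyloxy)phenoxy]phenol; 10 trichloroethylene (2 equiv)
Product: 16 (E)-1,2-dichlorovinyl 2,6-bis(benzyloxy)-4-[2,4,6-tris(benzyloxy)phenoxy]phenyl ether
Conditions: K2CO3, DMF, 70 °C
Reagents that add atoms: none
Why: Same reaction as in step 6, in which dichloroacetylene 11 is formed again in the flask from 10 and carbonate and the hindered phenoxide of 9 adds to it in anti fashion; the diaryl ether and benzyl ethers are inert to carbonate in DMF.

Step 9
Reactants: 16 (E)-1,2-dichlorovinyl 2,6-bis(benzyloxy)-4-[2,4,6-tris(benzyloxy)phenoxy]phenyl ether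
Product: 19 ethynyl 2,6-bis(benzyloxy)-4-[2,4,6-tris(benzyloxy)phenoxy]phenyl ether, via chloroethynyl ether 17 (not isolated), via lithium acetylide 18 (not isolated)
Conditions: n-BuLi (2.3 equiv), THF, −78 °C; then H2O, −78 to 0 °C
Reagents that add atoms: none
Why: Same elimination, chlorine–lithium exchange and protonation sequence as in step 7; the low temperature and limited excess of n-BuLi should spare the five benzyl ethers and the diaryl ether.

Step 10
Reactants: 19 ethynyl 2,6-bis(benzyloxy)-4-[2,4,6-tris(benzyloxy)phenoxy]phenyl ether; 20 trichloroacetyl chloride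
Product: 22 4,4-dichloro-3-{2,6-bis(benzyloxy)-4-[2,4,6-tris(benzyloxy)phenoxy]phenoxy}cyclobut-2-en-1-one, via dichloroketene 21 (not isolated)
Conditions: Zn (activated dust), Et2O/DME, rt, slow addition of 20
Reagents that add atoms: none
Why: (2+2) cycloaddition of electrophilic dichloroketene, released from 20 by zinc, with the electron-rich alkyne, a reaction established for alkynes and alkoxyalkynes; the nucleophilic terminal carbon of the ynol ether bonds to the ketene carbonyl carbon, which places the aryloxy group at C3, and DME ties up the ZnCl2 formed.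

Step 11
Reactants: 22 4,4-dichloro-3-{2,6-bis(benzyloxy)-4-[2,4,6-tris(benzyloxy)phenoxy]phenoxy}cyclobut-2-en-1-one
Product: 23 3-{2,6-bis(benzyloxy)-4-[2,4,6-tris(benzyloxy)phenoxy]phenoxy}cyclobut-2-en-1-one
Conditions: Zn dust, AcOH, TMEDA, THF, 0 °C to rt
Reagents that add atoms: none
Why: Reductive removal of both chlorines alpha to the ketone by zinc through zinc enolates that acetic acid protonates, the standard dechlorination of dichloroketene–alkyne adducts; TMEDA buffers the medium and the non-nucleophilic solvent avoids exchange of the vinylogous aryl ester.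

Step 12
Reactants: 23 3-{2,6-bis(benzyloxy)-4-[2,4,6-tris(benzyloxy)phenoxy]phenoxy}cyclobut-2-en-1-one; 15 ethynyl 2,4,6-tris(benzyloxy)phenyl ether
Product: 28 3-[2,4,6-tris(benzyloxy)phenoxy]-5-{2,6-bis(benzyloxy)-4-[2,4,6-tris(benzyloxy)phenoxy]phenoxy}phenol (octa-O-benzyl tetramer), via vinylketene 24 (not isolated), via 4-alkenylcyclobutenone 25 (not isolated), via dienylketene 26 (not isolated), via cyclohexadienone 27 (not isolated)
Conditions: toluene (degassed), 80 to 110 °C, 23 added slowly to 15 (1.5 equiv); then KOH (2 equiv), MeOH/THF, rt; then saturated aqueous NH4Cl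
Reagents that add atoms: none
Why: Proposed new method: heating 23 should cause a reversible four-electron electrocyclic opening of its C1–C4 bond to vinylketene 24, whose ketene C=C adds (2+2) to ynol ether 15 to give 25, and a second four-electron opening then gives dienylketene 26, six-electron electrocyclization gives dienone 27 and tautomerization gives phenol 28. The closest known reaction is the Danheiser benzannulation of cyclobutenones with alkoxy- or siloxyalkynes, which gives resorcinol monoethers; the extension here is an aryloxy group on both partners, leading to a phloroglucinol diether. Ring A is the only ring closed in the product, by six-electron electrocyclization that bonds the ketene carbonyl carbon to the terminal CH2 carbon, while the four-membered ring of 25 is a transient closed by the (2+2) addition. No stereocentre is created in the product, since the sp3 centre of 25 is destroyed on ring opening and ring A is aromatic. The selectivity needed is the regiochemistry of the (2+2) addition, so that the three ring A oxygens end up mutually meta, and it is secured by the polarization of 15, whose nucleophilic terminal CH carbon attacks the electrophilic ketene carbonyl carbon. The aryl ynol ether has no β-hydrogen for retro-ene loss of a ketene, the aryloxy donor on 23 is weaker than alkoxy so the first opening should stay thermally accessible, slow addition of 23 to excess 15 keeps the ketene concentration low, and the closing KOH treatment in methanol, the usual finish of such benzannulations, converts the product into its potassium phenoxide and returns any phenol that a ketene has acylated before aqueous NH4Cl reprotonates it under conditions too mild to hydrate the remaining ynol ether.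

Step 13
Reactants: 28 3-[2,4,6-tris(benzyloxy)phenoxy]-5-{2,6-bis(benzyloxy)-4-[2,4,6-tris(benzyloxy)phenoxy]phenoxy}phenol
Product: 29 CNP0159471.0, 3-(2,4,6-trihydroxyphenoxy)-5-[2,6-dihydroxy-4-(2,4,6-trihydroxyphenoxy)phenoxy]phenol
Conditions: H2 (1 atm), Pd/C (10% palladium on carbon), THF/MeOH, rt, isolation under argon
Reagents that add atoms: none
Why: Hydrogenolysis of the eight benzylic C–O bonds on palladium, under which diaryl ether bonds and the arene rings are inert at atmospheric pressure and room temperature; the achiral polyphenol is handled under inert gas to avoid air oxidation.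

Compound list
1 | 2,4,6-trihydroxybenzaldehyde | O=Cc1c(O)cc(O)cc1O | starting material
2 | 2,4,6-tris(benzyloxy)benzaldehyde | O=Cc1c(OCc2ccccc2)cc(OCc2ccccc2)cc1OCc1ccccc1 | intermediate
3 | 2,4,6-tris(benzyloxy)phenyl formate (formed in situ) | O=COc1c(OCc2ccccc2)cc(OCc2ccccc2)cc1OCc1ccccc1 | intermediate
4 | 2,4,6-tris(benzyloxy)phenol | Oc1c(OCc2ccccc2)cc(OCc2ccccc2)cc1OCc1ccccc1 | intermediate
5 | 2,4,6-trifluorobenzaldehyde | O=Cc1c(F)cc(F)cc1F | starting material
6 | 2,6-difluoro-4-[2,4,6-tris(benzyloxy)phenoxy]benzaldehyde | O=Cc1c(F)cc(Oc2c(OCc3ccccc3)cc(OCc3ccccc3)cc2OCc2ccccc2)cc1F | intermediate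
7 | 2,6-bis(benzyloxy)-4-[2,4,6-tris(benzyloxy)phenoxy]benzaldehyde | O=Cc1c(OCc2ccccc2)cc(Oc2c(OCc3ccccc3)cc(OCc3ccccc3)cc2OCc2ccccc2)cc1OCc1ccccc1 | intermediate
8 | 2,6-bis(benzyloxy)-4-[2,4,6-tris(benzyloxy)phenoxy]phenyl formate (formed in situ) | O=COc1c(OCc2ccccc2)cc(Oc2c(OCc3ccccc3)cc(OCc3ccccc3)cc2OCc2ccccc2)cc1OCc1ccccc1 | intermediate
9 | 2,6-bis(benzyloxy)-4-[2,4,6-tris(benzyloxy)phenoxy]phenol | Oc1c(OCc2ccccc2)cc(Oc2c(OCc3ccccc3)cc(OCc3ccccc3)cc2OCc2ccccc2)cc1OCc1ccccc1 | intermediate
10 | trichloroethylene | ClC=C(Cl)Cl | starting material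
11 | dichloroacetylene (formed in situ) | ClC#CCl | intermediate
12 | (E)-1,2-dichlorovinyl 2,4,6-tris(benzyloxy)phenyl ether | Cl/C=C(/Cl)Oc1c(OCc2ccccc2)cc(OCc2ccccc2)cc1OCc1ccccc1 | intermediate
13 | chloroethynyl 2,4,6-tris(benzyloxy)phenyl ether (formed in situ) | ClC#COc1c(OCc2ccccc2)cc(OCc2ccccc2)cc1OCc1ccccc1 | intermediate
14 | lithium [2,4,6-tris(benzyloxy)phenoxy]acetylide (formed in situ) | [Li]C#COc1c(OCc2ccccc2)cc(OCc2ccccc2)cc1OCc1ccccc1 | intermediate
15 | ethynyl 2,4,6-tris(benzyloxy)phenyl ether | C#COc1c(OCc2ccccc2)cc(OCc2ccccc2)cc1OCc1ccccc1 | intermediate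
16 | (E)-1,2-dichlorovinyl 2,6-bis(benzyloxy)-4-[2,4,6-tris(benzyloxy)phenoxy]phenyl ether | Cl/C=C(/Cl)Oc1c(OCc2ccccc2)cc(Oc2c(OCc3ccccc3)cc(OCc3ccccc3)cc2OCc2ccccc2)cc1OCc1ccccc1 | intermediate
17 | chloroethynyl 2,6-bis(benzyloxy)-4-[2,4,6-tris(benzyloxy)phenoxy]phenyl ether (formed in situ) | ClC#COc1c(OCc2ccccc2)cc(Oc2c(OCc3ccccc3)cc(OCc3ccccc3)cc2OCc2ccccc2)cc1OCc1ccccc1 | intermediate
18 | lithium {2,6-bis(benzyloxy)-4-[2,4,6-tris(benzyloxy)phenoxy]phenoxy}acetylide (formed in situ) | [Li]C#COc1c(OCc2ccccc2)cc(Oc2c(OCc3ccccc3)cc(OCc3ccccc3)cc2OCc2ccccc2)cc1OCc1ccccc1 | intermediate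
19 | ethynyl 2,6-bis(benzyloxy)-4-[2,4,6-tris(benzyloxy)phenoxy]phenyl ether | C#COc1c(OCc2ccccc2)cc(Oc2c(OCc3ccccc3)cc(OCc3ccccc3)cc2OCc2ccccc2)cc1OCc1ccccc1 | intermediate
20 | trichloroacetyl chloride | O=C(Cl)C(Cl)(Cl)Cl | starting material
21 | dichloroketene (formed in situ) | O=C=C(Cl)Cl | intermediate
22 | 4,4-dichloro-3-{2,6-bis(benzyloxy)-4-[2,4,6-tris(benzyloxy)phenoxy]phenoxy}cyclobut-2-en-1-one | O=C1C=C(Oc2c(OCc3ccccc3)cc(Oc3c(OCc4ccccc4)cc(OCc4ccccc4)cc3OCc3ccccc3)cc2OCc2ccccc2)C1(Cl)Cl | intermediate
23 | 3-{2,6-bis(benzyloxy)-4-[2,4,6-tris(benzyloxy)phenoxy]phenoxy}cyclobut-2-en-1-one | O=C1C=C(Oc2c(OCc3ccccc3)cc(Oc3c(OCc4ccccc4)cc(OCc4ccccc4)cc3OCc3ccccc3)cc2OCc2ccccc2)C1 | intermediate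
24 | vinylketene, 3-{2,6-bis(benzyloxy)-4-[2,4,6-tris(benzyloxy)phenoxy]phenoxy}buta-1,3-dien-1-one (formed in situ) | O=C=CC(=C)Oc1c(OCc2ccccc2)cc(Oc2c(OCc3ccccc3)cc(OCc3ccccc3)cc2OCc2ccccc2)cc1OCc1ccccc1 | intermediate
25 | racemic 4-(1-{2,6-bis(benzyloxy)-4-[2,4,6-tris(benzyloxy)phenoxy]phenoxy}ethenyl)-3-[2,4,6-tris(benzyloxy)phenoxy]cyclobut-2-en-1-one (formed in situ) | O=C1C=C(Oc2c(OCc3ccccc3)cc(OCc3ccccc3)cc2OCc2ccccc2)C1C(=C)Oc1c(OCc2ccccc2)cc(Oc2c(OCc3ccccc3)cc(OCc3ccccc3)cc2OCc2ccccc2)cc1OCc1ccccc1 | intermediate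
26 | dienylketene, (3E)-3-[2,4,6-tris(benzyloxy)phenoxy]-5-{2,6-bis(benzyloxy)-4-[2,4,6-tris(benzyloxy)phenoxy]phenoxy}hexa-1,3,5-trien-1-one, carbon chain cis across C3=C4 (formed in situ) | O=C=C/C(Oc1c(OCc2ccccc2)cc(OCc2ccccc2)cc1OCc1ccccc1)=C\C(=C)Oc1c(OCc2ccccc2)cc(Oc2c(OCc3ccccc3)cc(OCc3ccccc3)cc2OCc2ccccc2)cc1OCc1ccccc1 | intermediate
27 | 3-[2,4,6-tris(benzyloxy)phenoxy]-5-{2,6-bis(benzyloxy)-4-[2,4,6-tris(benzyloxy)phenoxy]phenoxy}cyclohexa-2,4-dien-1-one (formed in situ) | O=C1C=C(Oc2c(OCc3ccccc3)cc(OCc3ccccc3)cc2OCc2ccccc2)C=C(Oc2c(OCc3ccccc3)cc(Oc3c(OCc4ccccc4)cc(OCc4ccccc4)cc3OCc3ccccc3)cc2OCc2ccccc2)C1 | intermediate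
28 | 3-[2,4,6-tris(benzyloxy)phenoxy]-5-{2,6-bis(benzyloxy)-4-[2,4,6-tris(benzyloxy)phenoxy]phenoxy}phenol (octa-O-benzyl tetramer) | Oc1cc(Oc2c(OCc3ccccc3)cc(OCc3ccccc3)cc2OCc2ccccc2)cc(Oc2c(OCc3ccccc3)cc(Oc3c(OCc4ccccc4)cc(OCc4ccccc4)cc3OCc3ccccc3)cc2OCc2ccccc2)c1 | intermediate
29 | CNP0159471.0, 3-(2,4,6-trihydroxyphenoxy)-5-[2,6-dihydroxy-4-(2,4,6-trihydroxyphenoxy)phenoxy]phenol (achiral) | Oc1cc(Oc2c(O)cc(O)cc2O)cc(Oc2c(O)cc(Oc3c(O)cc(O)cc3O)cc2O)c1 | target

Total step count: 13 steps.
Longest linear sequence: 11 steps (steps 1, 2, 3, 4, 5, 8, 9, 10, 11, 12, 13, from compound 1 to compound 29); steps 6 and 7 form the short branch to ynol ether 15.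

Steps most likely to fail

1. Step 12 (proposed new method). The donor-substituted cyclobutenone may open too slowly, so that thermal oligomerization of the ynol ether or acylation of the product phenol by the ketene intermediates outruns the benzannulation. The fallback uses known copper-catalysed Ullmann diaryl ether couplings, which tolerate di-ortho-substituted phenols, and sets out from phenols 4 and 9. Phenol 4 is coupled (CuI, picolinic acid, K3PO4, DMSO, 90 °C) with an excess of bought 1-(benzyloxy)-3,5-dibromobenzene F1 to give 1-(benzyloxy)-3-bromo-5-[2,4,6-tris(benzyloxy)phenoxy]benzene F2. A second coupling of the remaining bromide with phenol 9 under the same catalyst should give the nona-O-benzyl tetramer 1-(benzyloxy)-3-[2,4,6-tris(benzyloxy)phenoxy]-5-{2,6-bis(benzyloxy)-4-[2,4,6-tris(benzyloxy)phenoxy]phenoxy}benzene F3. Hydrogenolysis of its nine benzyl ethers under the conditions of step 13 comes back to the route at target 29.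

2. Step 10. The ZnCl2 formed may promote oligomerization of the aryl ynol ether, or chlorine migration and ring opening of the dichlorocyclobutenone, before it can be reduced. The fallback sets out from ynol ether 19 and replaces the halogenated ketene by the parent compound: ketene F4, generated in a separate pyrolysis apparatus, is passed into a CH2Cl2 solution of 19 at 0 °C. The (2+2) addition of ketene to alkoxyalkynes is known and should give cyclobutenone 23 directly, where the route is rejoined, so that neither 22 nor the zinc reduction of step 11 is needed.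

3. Step 4. Hydride transfer from benzyloxide to the formyl group (Meerwein–Ponndorf–Verley or Cannizzaro type) and ipso displacement of the para aryloxy group may compete with fluoride displacement. The fallback sets out from phenol 4 and uses a nitrile, which is inert to alkoxide, as the activating group. SNAr of 4 (K2CO3, DMF) on bought 2,4,6-trifluorobenzonitrile F5 should give 2,6-difluoro-4-[2,4,6-tris(benzyloxy)phenoxy]benzonitrile F6. Sodium benzyloxide (BnOH, NaH, THF/DMF) then replaces both fluorines to give 2,6-bis(benzyloxy)-4-[2,4,6-tris(benzyloxy)phenoxy]benzonitrile F7. Reduction with i-Bu2AlH (toluene, −78 to 0 °C) gives, after protonation, 2,6-bis(benzyloxy)-4-[2,4,6-tris(benzyloxy)phenoxy]benzaldimine F8, which aqueous HCl hydrolyses to aldehyde 7, where the route is rejoined.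

Further compounds
F1 | step 12 | 1-(benzyloxy)-3,5-dibromobenzene (bought) | Brc1cc(Br)cc(OCc2ccccc2)c1
F2 | step 12 | 1-(benzyloxy)-3-bromo-5-[2,4,6-tris(benzyloxy)phenoxy]benzene | Brc1cc(OCc2ccccc2)cc(Oc2c(OCc3ccccc3)cc(OCc3ccccc3)cc2OCc2ccccc2)c1
F3 | step 12 | 1-(benzyloxy)-3-[2,4,6-tris(benzyloxy)phenoxy]-5-{2,6-bis(benzyloxy)-4-[2,4,6-tris(benzyloxy)phenoxy]phenoxy}benzene (nona-O-benzyl tetramer) | c1ccccc1COc1cc(Oc2c(OCc3ccccc3)cc(OCc3ccccc3)cc2OCc2ccccc2)cc(Oc2c(OCc3ccccc3)cc(Oc3c(OCc4ccccc4)cc(OCc4ccccc4)cc3OCc3ccccc3)cc2OCc2ccccc2)c1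
F4 | step 10 | ketene | C=C=O
F5 | step 4 | 2,4,6-trifluorobenzonitrile (bought) | N#Cc1c(F)cc(F)cc1F
F6 | step 4 | 2,6-difluoro-4-[2,4,6-tris(benzyloxy)phenoxy]benzonitrile | N#Cc1c(F)cc(Oc2c(OCc3ccccc3)cc(OCc3ccccc3)cc2OCc2ccccc2)cc1F
F7 | step 4 | 2,6-bis(benzyloxy)-4-[2,4,6-tris(benzyloxy)phenoxy]benzonitrile | N#Cc1c(OCc2ccccc2)cc(Oc2c(OCc3ccccc3)cc(OCc3ccccc3)cc2OCc2ccccc2)cc1OCc1ccccc1
F8 | step 4 | 2,6-bis(benzyloxy)-4-[2,4,6-tris(benzyloxy)phenoxy]benzaldimine | N=Cc1c(OCc2ccccc2)cc(Oc2c(OCc3ccccc3)cc(OCc3ccccc3)cc2OCc2ccccc2)cc1OCc1ccccc1
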